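A direct plan would buy the finished arene: 1,3-dimethoxy-5-pentylbenzene A1 would be formylated to aldehyde A2, one half oxidised to acid A3 and the other half demethylated to dihydroxy aldehyde A4.
A3 and A4 would be esterified to depside aldehyde A5, the remaining phenol methylated to trimethoxy depside aldehyde A6, and the formyl group of A6 oxidised to the carboxylic acid in the last step.
Weak point 1, the demethylation of A2 to A4 and the later methylation of A5: two methyl ethers would be removed to put one back, three operations that build nothing.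
Weak point 2, the final chlorite oxidation: the carboxyl carbon of ring B would travel as a formyl group and be oxidised on the complete depside, where two electron-rich rings meet hypochlorous acid and the aryl ester meets an aqueous oxidant.
Weak point 3, the esterification of A3 with A4: a di-ortho-substituted acid would have to acylate one of two free hydroxyls with hydrogen bonding as the only control, and both rings would be bought ready-made and merely decorated.

**Retrosynthetic overview**
Ring A (acyl ring, C1'–C6') and ring B (acid ring, C1–C6) are the same tetraketide: carboxyl carbon on C1, oxygen on C2 and C4, pentyl on C6. Both would be folded from one open-chain precursor, diketo-dioxinone 7, a masked 3,5,7-trioxododecanoyl ketene.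
Key disconnection: the depside bond C7'(=O)–O–C4 and the ring A bond C1'–C6' are cut together. Heating 7 with ring B phenol 10 would let O4 capture the acylketene, and ring A would close by aldol condensation on the ester.
Ring B would be formed first, by amine-induced aldol aromatisation of 7 itself to benzodioxinone 8 (bond C1–C6), which benzyl alkoxide opens to 10. Ring A would be formed last, on the depside. 7 would come from 2,2,6-trimethyl-4H-1,3-dioxin-4-one, acetyl chloride and a hexanoyl Weinreb amide by two Claisen-type acylations.
Both carboxyl carbons stay at the acid oxidation level throughout (no formyl group, no chlorite), no ether is ever cleaved (the three methyl groups go on once), and the depside ester is made by ketene capture, not from a hindered acid.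

Key step: step 5

Remark: the target has no stereocentre, and N-methoxy-N-methylhexanamide is taken as a catalogue compound.

**Route**

Step 1
Reactants: 1 2,2,6-trimethyl-4H-1,3-dioxin-4-one; 2 acetyl chloride
Product: 4 2,2-dimethyl-6-(2-oxopropyl)-4H-1,3-dioxin-4-one, via lithium dienolate 3 (not isolated)
Conditions: 1 (2.0 equiv), LiN(SiMe3)2 (2.0 equiv), THF, −78 °C, 1 h; then 2 (1.0 equiv), −78 °C to −20 °C; aq. NH4Cl
Reagents that add atoms: none
Why: Vinylogous Claisen acylation: LiN(SiMe3)2 removes a proton from the 6-methyl group, the extended lithium dienolate 3 is acylated by 2 at this γ-carbon, and the second equivalent of 3 takes up the acidic proton of the product, which stops a second acylation; no stereocentre is formed.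

Step 2
Reactants: 4 2,2-dimethyl-6-(2-oxopropyl)-4H-1,3-dioxin-4-one; 5 N-methoxy-N-methylhexanamide
Product: 7 6-(2,4-dioxononyl)-2,2-dimethyl-4H-1,3-dioxin-4-one, via dilithium dianion 6 (not isolated)
Conditions: LiN(i-Pr)2 (2.2 equiv), THF, −78 °C, 1 h; then 5 (1.1 equiv), −78 °C to −40 °C; aq. HCl to pH 3
Reagents that add atoms: none
Why: Claisen-type γ-acylation of a β-dicarbonyl dianion with a Weinreb amide: the second deprotonation takes place at the terminal methyl group of 4, this more basic and less hindered carbon of dianion 6 attacks 5, and the chelated tetrahedral adduct prevents over-addition until the acidic quench; no stereocentre is formed.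

Step 3
Reactants: 7 6-(2,4-dioxononyl)-2,2-dimethyl-4H-1,3-dioxin-4-one (larger portion of the batch)
Product: 8 7-hydroxy-2,2-dimethyl-5-pentyl-4H-1,3-benzodioxin-4-one
Conditions: Et3N (3 equiv), CH2Cl2, rt, 16 h; wash with dilute aq. HCl
Reagents that add atoms: none
Why: Base-induced aldol condensation with aromatisation of a diketo-dioxinone: triethylamine enolises 7, C5 of the dioxinone ring adds to the C4 ketone of the side chain in a 6-(enolendo)-exo-trig closure that forms bond C1–C6 of ring B, and loss of water with enolisation gives the phenol with the carboxyl carbon and the 2-oxygen still joined as the isopropylidene acetal, so that ring B is built at room temperature without an acylketene; no stereocentre is formed.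

Step 4
Reactants: 8 7-hydroxy-2,2-dimethyl-5-pentyl-4H-1,3-benzodioxin-4-one; 9 benzyl alcohol
Product: 10 benzyl 2,4-dihydroxy-6-pentylbenzoate
Conditions: 9 (3 equiv), NaH (2.5 equiv), THF, 0 °C to 60 °C, 6 h; aq. NH4Cl
Reagents that add atoms: none
Why: Alkoxide opening of a 2,2-dimethyl-1,3-benzodioxin-4-one (transesterification): sodium benzyloxide adds to the C4 carbonyl, the tetrahedral adduct expels the hemiketal oxygen O3, and loss of acetone leaves the 2-phenoxide of the benzyl ester, the excess of alkoxide and gentle heating making up for the deactivation of the carbonyl by the 7-phenoxide; no stereocentre is formed.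

Step 5
Reactants: 7 6-(2,4-dioxononyl)-2,2-dimethyl-4H-1,3-dioxin-4-one (remaining portion of the batch); 10 benzyl 2,4-dihydroxy-6-pentylbenzoate
Product: 13 benzyl 4-[(2,4-dihydroxy-6-pentylbenzoyl)oxy]-2-hydroxy-6-pentylbenzoate, via acylketene 11 (not isolated), via aryl triketo ester 12 (not isolated)
Conditions: 7 (1.0 equiv), 10 (1.5 equiv), toluene, 110 °C, 1 h; then Bu4NOAc (0.3 equiv), CH2Cl2, rt; then CF3CO2H (0.5 equiv), rt; excess 10 recovered
Reagents that add atoms: none
Why: Proposed new method: heating 7 should expel acetone by retro-[4+2] fragmentation to acylketene 11, to which the free, non-chelated 4-OH of 10 adds through a six-membered pseudopericyclic transition state to give aryl triketo ester 12, so that the depside C(=O)–O bond is made by ketene capture and not by acylation with a hindered acid. The closest known reaction types are the thermolysis of diketo-dioxinones with alcohols followed by aldol aromatisation to alkyl β-resorcylates, and the capture of dioxinone-derived acylketenes by phenols to aryl acetoacetates; new here is their union, with a phenol as the trap and the aromatisation of an aryl triketo ester. Ring A then closes by a 6-(enolendo)-exo-trig aldol addition of C2 of the chain (between the ester and C3 carbonyl groups) to the C7 ketone, which forms the C1'–C6' bond, and loss of water with enolisation gives the aromatic ring with 2'-OH, 4'-OH and the 6'-pentyl chain in place. The step needs site selectivity between the two hydroxyls of 10, secured by the hydrogen bond of the 2-OH to the benzyl ester carbonyl and by the excess of 10, and aldol closure in preference to Claisen or lactone closure with loss of the phenol, for which a weakly basic acetate in an aprotic solvent at room temperature is chosen in place of an alkoxide. No stereocentre is formed.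

Step 6
Reactants: 13 benzyl 4-[(2,4-dihydroxy-6-pentylbenzoyl)oxy]-2-hydroxy-6-pentylbenzoate
Product: 14 benzyl 4-[(2,4-dimethoxy-6-pentylbenzoyl)oxy]-2-methoxy-6-pentylbenzoate
Conditions: MeI (10 equiv), K2CO3 (6 equiv), acetone, reflux, 16 h
Reagents that add atoms: iodomethane, CI
Why: Williamson ether synthesis: K2CO3 deprotonates the three phenols and MeI methylates first the free 4'-OH and then the two hydrogen-bonded ortho hydroxyls, while the depside carbonyl is shielded by its two ortho substituents and deactivated by electron-rich ring A, and the benzyl ester is inert; no stereocentre is formed.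

Step 7
Reactants: 14 benzyl 4-[(2,4-dimethoxy-6-pentylbenzoyl)oxy]-2-methoxy-6-pentylbenzoate
Product: 15 planaic acid, 4-[(2,4-dimethoxy-6-pentylbenzoyl)oxy]-2-methoxy-6-pentylbenzoic acid
Conditions: H2 (1 atm), Pd/C (10 wt % palladium on carbon), EtOAc, rt
Reagents that add atoms: none
Why: Catalytic hydrogenolysis of the benzyl ester over Pd/C at neutral pH should set the carboxylic acid of ring B free and leave the aryl ester of the depside and the three aryl methyl ethers untouched; no stereocentre is formed.

**Compound list**

1 | 2,2,6-trimethyl-4H-1,3-dioxin-4-one | CC1=CC(=O)OC(C)(C)O1 | starting material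
2 | acetyl chloride | CC(Cl)=O | starting material
3 | lithium 2,2-dimethyl-6-methylidene-6H-1,3-dioxin-4-olate (lithium dienolate of 1) | [Li+].C=C1C=C([O-])OC(C)(C)O1 | intermediate (not isolated)
4 | 2,2-dimethyl-6-(2-oxopropyl)-4H-1,3-dioxin-4-one | CC(=O)CC1=CC(=O)OC(C)(C)O1 | intermediate
5 | N-methoxy-N-methylhexanamide | CCCCCC(=O)N(C)OC | starting material
6 | dilithium 2,2-dimethyl-6-(2-oxidoprop-2-en-1-ylidene)-6H-1,3-dioxin-4-olate (dianion of 4) | [Li+].[Li+].C=C([O-])C=C1C=C([O-])OC(C)(C)O1 | intermediate (not isolated)
7 | 6-(2,4-dioxononyl)-2,2-dimethyl-4H-1,3-dioxin-4-one | CCCCCC(=O)CC(=O)CC1=CC(=O)OC(C)(C)O1 | intermediate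
8 | 7-hydroxy-2,2-dimethyl-5-pentyl-4H-1,3-benzodioxin-4-one | CCCCCc1cc(O)cc2OC(C)(C)OC(=O)c12 | intermediate
9 | benzyl alcohol | OCc1ccccc1 | starting material
10 | benzyl 2,4-dihydroxy-6-pentylbenzoate | CCCCCc1cc(O)cc(O)c1C(=O)OCc1ccccc1 | intermediate
11 | 3,5,7-trioxododec-1-en-1-one (acylketene) | CCCCCC(=O)CC(=O)CC(=O)C=C=O | intermediate (not isolated)
12 | benzyl 2-hydroxy-6-pentyl-4-[(3,5,7-trioxododecanoyl)oxy]benzoate | CCCCCC(=O)CC(=O)CC(=O)CC(=O)Oc1cc(O)c(C(=O)OCc2ccccc2)c(CCCCC)c1 | intermediate (not isolated)
13 | benzyl 4-[(2,4-dihydroxy-6-pentylbenzoyl)oxy]-2-hydroxy-6-pentylbenzoate | CCCCCc1cc(O)cc(O)c1C(=O)Oc1cc(O)c(C(=O)OCc2ccccc2)c(CCCCC)c1 | intermediate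
14 | benzyl 4-[(2,4-dimethoxy-6-pentylbenzoyl)oxy]-2-methoxy-6-pentylbenzoate | CCCCCc1cc(OC)cc(OC)c1C(=O)Oc1cc(OC)c(C(=O)OCc2ccccc2)c(CCCCC)c1 | intermediate
15 | planaic acid, 4-[(2,4-dimethoxy-6-pentylbenzoyl)oxy]-2-methoxy-6-pentylbenzoic acid | CCCCCc1cc(OC(=O)c2c(CCCCC)cc(OC)cc2OC)cc(OC)c1C(=O)O | target

**Summary**

Total step count: 7. Longest linear sequence: 7 steps (1 → 4 → 7 → 8 → 10 → 13 → 14 → 15; 7 is used twice).

Steps most likely to fail:

Step 5 (proposed new method). A phenol captures acylketene 11 more slowly and more reversibly than an alcohol. Intramolecular closure of 11 to a 4-hydroxy-2-pyrone, acylation of the chelated 2-OH, or Claisen or lactone closure of 12 with expulsion of the phenol may therefore take over. The fallback uses known chemistry, sets out from 10 and comes back at 14. 10 would be methylated twice (MeI, K2CO3, acetone) to benzyl 2,4-dimethoxy-6-pentylbenzoate F1 and hydrogenolysed (H2, Pd/C) to 2,4-dimethoxy-6-pentylbenzoic acid F2. F2 would be activated with (CF3CO)2O in toluene as 2,4-dimethoxy-6-pentylbenzoic trifluoroacetic anhydride F3, which would acylate the free 4-OH of a second portion of 10 to give benzyl 4-[(2,4-dimethoxy-6-pentylbenzoyl)oxy]-2-hydroxy-6-pentylbenzoate F4. Methylation of the remaining phenol as in step 6 would give 14.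

Step 4. The phenoxide formed from the 7-OH of 8 donates into the C4 carbonyl, so the opening by benzyloxide may stall, and harsher conditions may cleave the new ester again. The fallback sets out from 7 and comes back at 10, and makes the ester bond before the ring instead of after it. 7 would be heated with benzyl alcohol in toluene at 110 °C, so that acylketene 11 is captured as benzyl 3,5,7-trioxododecanoate F5. Aldol closure of this triketo ester with CsOAc in i-PrOH/CH2Cl2 and dehydration with HCl in i-PrOH would give 10.

Step 6. Etherification of the two hydrogen-bonded hydroxyls may be slow, so that carbonate-induced acyl transfer or cleavage of the depside ester competes. The fallback sets out from 10 and comes back at 14, and does no methylation on a depside. The free 4-OH of 10 would be protected (MOMCl, i-Pr2NEt, CH2Cl2) as benzyl 2-hydroxy-4-(methoxymethoxy)-6-pentylbenzoate F6. The chelated 2-OH would be methylated on this robust monocyclic ester (MeI, K2CO3, DMF) to benzyl 2-methoxy-4-(methoxymethoxy)-6-pentylbenzoate F7, and the acetal cleaved (HCl, MeOH) to benzyl 4-hydroxy-2-methoxy-6-pentylbenzoate F8. Acylation of F8 with 2,4-dimethoxy-6-pentylbenzoic acid F2 through 2,4-dimethoxy-6-pentylbenzoic trifluoroacetic anhydride F3, both made as in the fallback for step 5, would give 14 directly.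

Further compounds
F1 | step 5 | benzyl 2,4-dimethoxy-6-pentylbenzoate | CCCCCc1cc(OC)cc(OC)c1C(=O)OCc1ccccc1
F2 | step 5 | 2,4-dimethoxy-6-pentylbenzoic acid | CCCCCc1cc(OC)cc(OC)c1C(=O)O
F3 | step 5 | 2,4-dimethoxy-6-pentylbenzoic trifluoroacetic anhydride | CCCCCc1cc(OC)cc(OC)c1C(=O)OC(=O)C(F)(F)F
F4 | step 5 | benzyl 4-[(2,4-dimethoxy-6-pentylbenzoyl)oxy]-2-hydroxy-6-pentylbenzoate | CCCCCc1cc(OC)cc(OC)c1C(=O)Oc1cc(O)c(C(=O)OCc2ccccc2)c(CCCCC)c1
F5 | step 4 | benzyl 3,5,7-trioxododecanoate | CCCCCC(=O)CC(=O)CC(=O)CC(=O)OCc1ccccc1
F6 | step 6 | benzyl 2-hydroxy-4-(methoxymethoxy)-6-pentylbenzoate | CCCCCc1cc(OCOC)cc(O)c1C(=O)OCc1ccccc1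
F7 | step 6 | benzyl 2-methoxy-4-(methoxymethoxy)-6-pentylbenzoate | CCCCCc1cc(OCOC)cc(OC)c1C(=O)OCc1ccccc1
F8 | step 6 | benzyl 4-hydroxy-2-methoxy-6-pentylbenzoate | CCCCCc1cc(O)cc(OC)c1C(=O)OCc1ccccc1
A1 | direct plan | 1,3-dimethoxy-5-pentylbenzene | CCCCCc1cc(OC)cc(OC)c1
A2 | direct plan | 2,4-dimethoxy-6-pentylbenzaldehyde | CCCCCc1cc(OC)cc(OC)c1C=O
A3 | direct plan | 2,4-dimethoxy-6-pentylbenzoic acid | CCCCCc1cc(OC)cc(OC)c1C(=O)O
A4 | direct plan | 2,4-dihydroxy-6-pentylbenzaldehyde | CCCCCc1cc(O)cc(O)c1C=O
A5 | direct plan | 4-formyl-3-hydroxy-5-pentylphenyl 2,4-dimethoxy-6-pentylbenzoate | CCCCCc1cc(OC(=O)c2c(CCCCC)cc(OC)cc2OC)cc(O)c1C=O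
A6 | direct plan | 4-formyl-3-methoxy-5-pentylphenyl 2,4-dimethoxy-6-pentylbenzoate | CCCCCc1cc(OC(=O)c2c(CCCCC)cc(OC)cc2OC)cc(OC)c1C=O
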